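The data are calculated from invented constants.

The share of the charge standing in Ja did not move with the charge: at 20.0 h, Thursday's run, started at 0.094 M, held 22.4% and Friday's, started at 0.21 M, held 21.8%, while Jc read 15.0% in both. So I treated the loss of Ja as first-order and let fractions of the charge from both runs speak for a flask at 0.14 M.

| flask | Ja | remark | time |
|---|---|---|---|
| Thursday's | 0.094 M | run made earlier |  |
| Friday's | 0.21 M | run made earlier |  |
| flask | 0.14 M |  | 50 h |

| run | time / h | Jc / % | Ja / % |
|---|---|---|---|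
| Thursday's | 6.00 | 5.9 | 64.2 |
| Thursday's | 10.0 | 10.2 | 47.5 |
| Thursday's | 12.0 | 11.3 | 40.0 |
| Thursday's | 15.0 | 13.1 | 32.6 |
| Thursday's | 20.0 | 15.0 | 22.4 |
| Thursday's | 30.0 | 15.5 | 10.8 |
| Thursday's | 40.0 | 14.3 | 4.7 |
| Friday's | 6.00 | 6.0 | 63.6 |
| Friday's | 10.0 | 10.0 | 47.3 |
| Friday's | 12.0 | 11.5 | 39.8 |
| Friday's | 15.0 | 12.7 | 33.0 |
| Friday's | 20.0 | 15.0 | 21.8 |
| Friday's | 30.0 | 15.6 | 10.9 |
| Friday's | 40.0 | 14.8 | 4.6 |

(each reading ± 0.3 percentage points)

1. the best time, 50 h at the latest, for Jc
2. the amount of Jc, in percent of the Ja charged, at that time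



Those two Ja readings, averaged, gave a decay constant of 0.0755 /h. The time in which whatever is left of Ja halves, its half-life, came out at 9.18 h, and I used it as the clock. Near the first mark, at 10.0 h, Thursday's run held 47.5% Ja and 10.2% Jc, so 42.3% of the charge stood in something unread.

The next mark is where Jc's slope crosses zero, the balance at which Jc made equals Jc lost. Jc read higher at 30.0 h than at 20.0 h in both runs, and lower at 40.0 h than at 20.0 h, so I placed the peak before 30.0 h. I committed to 3 half-lives, 27.5 h, with a height near the reading of 15.6%. The last mark, 50 h, is 5.45 half-lives, which leaves 2.29% Ja, and my peak stands earlier than that limit.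

The forecast said “All steps therefore look first-order” and gave 27 h with 15.7%, a time earlier than mine.

The flask gives 15.9% at 27.0 h, which is 2.94 half-lives.

    Ja → Jb (k = 0.0750 /h)
    Jb ⇌ Jc (K = 0.480, k = 0.140 /h)
    Jc ⇌ Jd (K = 0.420, k = 0.220 /h)
    Jc → Je (k = 0.0770 /h)

Charged with half the Ja, this flask reaches a highest Jc of 15.9% of that charge. At 27.0 h the half-life leaves 13.0% Ja, and the flask holds 13.2%. For the same flask read at 12 h it leaves 40.4%, and that neighbour holds 41%.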